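Ring A is built, not substituted. Cutting its C3–C4 and C5–C6 bonds leaves a 3-substituted cyclobutenone, which already carries the ring B arm on the future C1, and a prenyl-bearing siloxyalkyne. Heating the pair sets off a pericyclic cascade (4π opening, ketene–alkyne [2+2], 4π opening, 6π closure) that closes ring A in one operation. It exploits the resorcinol pattern of ring A: oxygen on C3 and C5, prenyl on C4 between them, the bridge on C1 para to the prenyl group. In the cyclobutenone precursor ring B has its 2-methoxy group in place and O3 and O4 masked differently (benzyl, MOM), so the acetate can later reach O4 only.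

Key step: step 9

Remark on numbering and abbreviations: in each ring C1 carries the CH2CH2 bridge; ring B has OMe on C2, OH on C3 and OAc on C4. ArB stands for 3-(benzyloxy)-2-methoxy-4-(methoxymethoxy)phenyl and prenyl for 3-methylbut-2-enyl.
Remark on the design: O3 of ring B travels as a benzyl ether and O4 as a MOM ether, so no step has to distinguish two neighbouring free hydroxyls by acylation rate.
Assumption: 3-ethoxycyclobut-2-en-1-one and ethyl 4-methylpent-3-enoate are taken as purchasable.

Step 1
Reactants: 1 2,3,4-trihydroxybenzaldehyde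
Product: 2 2,3-dihydroxy-4-(methoxymethoxy)benzaldehyde
Conditions: MOMCl (1.05 equiv), i-Pr2NEt (1.1 equiv), THF, 0 °C
Reagents that add atoms: chloromethyl methyl ether, COCCl
Why: With one equivalent of amine base only the most acidic, non-chelated hydroxyl (O4, para to the formyl group) is ionised, so this Williamson-type O-alkylation should go to O4 while O2 stays locked in its hydrogen bond to the aldehyde.

Step 2
Reactants: 2 2,3-dihydroxy-4-(methoxymethoxy)benzaldehyde
Product: 3 3-(benzyloxy)-2-hydroxy-4-(methoxymethoxy)benzaldehyde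
Conditions: NaH (2.1 equiv), DMSO, 20 °C; BnBr (1.0 equiv); dilute HCl work-up
Reagents that add atoms: benzyl bromide, BrCc1ccccc1
Why: In the dianion the O2 phenoxide is delocalised into the formyl group, so the more basic O3 phenoxide should take the single equivalent of benzyl bromide (Williamson ether synthesis by regioselective catecholate dianion alkylation).

Step 3
Reactants: 3 3-(benzyloxy)-2-hydroxy-4-(methoxymethoxy)benzaldehyde
Product: 4 3-(benzyloxy)-2-methoxy-4-(methoxymethoxy)benzaldehyde
Conditions: MeI, K2CO3, DMF, 40 °C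
Reagents that add atoms: iodomethane, CI
Why: With O3 and O4 capped, Williamson methylation of the one remaining, chelated O2 phenol is unambiguous.

Step 4
Reactants: 4 3-(benzyloxy)-2-methoxy-4-(methoxymethoxy)benzaldehyde
Product: 5 2-(benzyloxy)-4-ethenyl-3-methoxy-1-(methoxymethoxy)benzene
Conditions: Ph3PCH3Br, KOt-Bu, THF, 0 → 25 °C
Reagents that add atoms: methyltriphenylphosphonium bromide, C[P+](c1ccccc1)(c1ccccc1)c1ccccc1.[Br-]
Why: Wittig methylenation of a non-enolisable aryl aldehyde with the unstabilised ylide is reliable and leaves the benzyl and MOM ethers alone.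

Step 5
Reactants: 5 2-(benzyloxy)-4-ethenyl-3-methoxy-1-(methoxymethoxy)benzene
Product: 7 2-(ArB)ethanol, via B-alkyl-9-BBN 6 (not isolated)
Conditions: 9-BBN, THF, 0 → 25 °C; then NaOH, H2O2, 0 °C
Reagents that add atoms: 9-borabicyclo[3.3.1]nonane, B1C2CCCC1CCC2 (boron of 6 only); hydrogen peroxide, OO
Why: Brown hydroboration–oxidation with the bulky 9-BBN places boron on the terminal carbon of the styrene, and alkaline peroxide turns the C–B bond into the primary alcohol without touching the ethers.

Step 6
Reactants: 7 2-(ArB)ethanol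
Product: 8 2-(benzyloxy)-4-(2-bromoethyl)-3-methoxy-1-(methoxymethoxy)benzene
Conditions: CBr4, PPh3, CH2Cl2, 0 °C
Reagents that add atoms: carbon tetrabromide, BrC(Br)(Br)Br
Why: Appel bromination converts the primary alcohol into the bromide under neutral conditions that spare the MOM acetal.

Step 7
Reactants: 8 2-(benzyloxy)-4-(2-bromoethyl)-3-methoxy-1-(methoxymethoxy)benzene; 9 3-ethoxycyclobut-2-en-1-one
Product: 12 3-[2-(ArB)ethyl]cyclobut-2-en-1-one, via Grignard reagent 10 (not isolated), via ethoxycyclobutenol 11 (not isolated)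
Conditions: Mg, THF, 25–40 °C; then 9, THF, −78 → 0 °C; then 1 M HCl, 0 °C
Reagents that add atoms: magnesium, [Mg] (in 10 only); water, O (exchanges into the carbonyl oxygen of 12)
Why: The primary Grignard reagent adds 1,2 to the vinylogous ester carbonyl, and brief cold dilute acid then ionises the tertiary allylic alcohol and hydrolyses the enol ether with loss of ethanol (Stork–Danheiser-type carbonyl transposition), which is too mild to cleave the aryl MOM ether.

Step 8
Reactants: 13 ethyl 4-methylpent-3-enoate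
Product: 16 triisopropyl[(5-methylhex-4-en-1-yn-1-yl)oxy]silane, via dibromo enolate 14 (not isolated), via lithium ynolate 15 (not isolated)
Conditions: CH2Br2, lithium 2,2,6,6-tetramethylpiperidide, THF, −78 °C, then 13; LiN(SiMe3)2, then n-BuLi, −78 → 25 °C; TIPSCl, −78 → 0 °C
Reagents that add atoms: dibromomethane, BrCBr (supplies the oxygen-bearing alkyne carbon); chlorotriisopropylsilane, CC(C)[Si](Cl)(C(C)C)C(C)C; lithium of 14 and 15 from LiN(SiMe3)2, [Li]N([Si](C)(C)C)[Si](C)(C)C, and n-BuLi, [Li]CCCC
Why: This is the Kowalski ester homologation stopped at the ynolate (acylation of dibromomethyllithium, enolisation, bromine–lithium exchange and 1,2-shift of the prenyl-bearing carbon), and the bulky silyl chloride should silylate the ynolate on oxygen.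

Step 9
Reactants: 12 3-[2-(ArB)ethyl]cyclobut-2-en-1-one; 16 triisopropyl[(5-methylhex-4-en-1-yn-1-yl)oxy]silane
Product: 21 5-[2-(ArB)ethyl]-2-prenyl-3-(triisopropylsilyloxy)phenol, via vinylketene 17 (not isolated), via alkenylcyclobutenone 18 (not isolated), via dienylketene 19 (not isolated), via cyclohexadienone 20 (not isolated)
Conditions: 16 (1.3 equiv), toluene, 80 °C then 110 °C, argon
Reagents that add atoms: none
Why: On heating, 12 undergoes 4π electrocyclic opening to vinylketene 17, which adds the siloxyalkyne in a ketene–alkyne [2+2] cycloaddition to give 18; 4π opening of 18 gives dienylketene 19, and its 6π electrocyclisation followed by tautomerisation of 20 should deliver phenol 21. The closest known reaction is the Danheiser benzannulation of cyclobutenones with trialkylsiloxyalkynes to monosilylated resorcinols. The [2+2] makes the two new skeletal bonds of ring A, C3–C4 and C5–C6, and the ring itself is closed between C2 and C3 by the thermally allowed disrotatory 6π electrocyclisation, driven on by aromatisation. No stereocenter is formed, since the one in 18 is transient and is erased on ring opening. The step needs regioselectivity in the [2+2]: the siloxy group makes the prenyl-bearing alkyne carbon the nucleophilic terminus, so it bonds to the electrophilic ketene carbonyl carbon, which places prenyl on C4 between the new hydroxyl and the silyloxy group and para to the bridge. The neutral thermal conditions should leave the prenyl alkene and the benzyl, MOM and methyl ethers untouched, and the slight excess of 16 keeps the product phenol from being acylated by 17.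

Step 10
Reactants: 21 5-[2-(ArB)ethyl]-2-prenyl-3-(triisopropylsilyloxy)phenol
Product: 23 2-(benzyloxy)-4-{2-[3,5-dimethoxy-4-prenylphenyl]ethyl}-3-methoxy-1-(methoxymethoxy)benzene, via resorcinol 22 (not isolated)
Conditions: Bu4NF, THF, 0 °C; then MeI, K2CO3, DMF, 25 °C
Reagents that add atoms: iodomethane, CI
Why: Fluoride cleaves the aryl silyl ether and the air-sensitive 2-prenylresorcinol is methylated twice in the same flask (Williamson ether synthesis), after which no free hydroxyl remains ortho to the prenyl group that could close a chroman.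

Step 11
Reactants: 23 2-(benzyloxy)-4-{2-[3,5-dimethoxy-4-prenylphenyl]ethyl}-3-methoxy-1-(methoxymethoxy)benzene
Product: 24 2-(benzyloxy)-4-{2-[3,5-dimethoxy-4-prenylphenyl]ethyl}-3-methoxyphenol
Conditions: conc. HCl (cat.), MeOH, 40 °C
Reagents that add atoms: none
Why: Acid-catalysed acetal exchange transfers the MOM group to methanol and frees only O4, while the benzyl and methyl ethers are stable and the prenyl alkene has no neighbouring hydroxyl to trap a cation.

Step 12
Reactants: 24 2-(benzyloxy)-4-{2-[3,5-dimethoxy-4-prenylphenyl]ethyl}-3-methoxyphenol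
Product: 25 2-(benzyloxy)-4-{2-[3,5-dimethoxy-4-prenylphenyl]ethyl}-3-methoxyphenyl acetate
Conditions: Ac2O, pyridine, DMAP (cat.), CH2Cl2, 0 °C
Reagents that add atoms: acetic anhydride, CC(=O)OC(C)=O
Why: DMAP-catalysed acylation of the single free phenol can place the acetate only on O4, because O3 is still benzylated.

Step 13
Reactants: 25 2-(benzyloxy)-4-{2-[3,5-dimethoxy-4-prenylphenyl]ethyl}-3-methoxyphenyl acetate
Product: 26 4-{2-[3,5-dimethoxy-4-prenylphenyl]ethyl}-2-hydroxy-3-methoxyphenyl acetate (target)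
Conditions: BCl3 (2 equiv), C6HMe5 (3 equiv), CH2Cl2, −78 °C; pH 7 buffer
Reagents that add atoms: none
Why: Lewis acid debenzylation with BCl3 and pentamethylbenzene as a non-basic benzyl cation scavenger cleaves aryl benzyl ethers at −78 °C, where the aryl methyl ethers, the aryl acetate and the trisubstituted alkene should survive, and the cold non-basic medium avoids acetyl migration from O4 to O3.

Compound list
1 | 2,3,4-trihydroxybenzaldehyde | O=Cc1ccc(O)c(O)c1O | starting material
2 | 2,3-dihydroxy-4-(methoxymethoxy)benzaldehyde | O=Cc1ccc(OCOC)c(O)c1O | intermediate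
3 | 3-(benzyloxy)-2-hydroxy-4-(methoxymethoxy)benzaldehyde | O=Cc1ccc(OCOC)c(OCc2ccccc2)c1O | intermediate
4 | 3-(benzyloxy)-2-methoxy-4-(methoxymethoxy)benzaldehyde | O=Cc1ccc(OCOC)c(OCc2ccccc2)c1OC | intermediate
5 | 2-(benzyloxy)-4-ethenyl-3-methoxy-1-(methoxymethoxy)benzene | C=Cc1ccc(OCOC)c(OCc2ccccc2)c1OC | intermediate
6 | 9-[2-(ArB)ethyl]-9-borabicyclo[3.3.1]nonane | COCOc1ccc(CCB2C3CCCC2CCC3)c(OC)c1OCc1ccccc1 | intermediate
7 | 2-[3-(benzyloxy)-2-methoxy-4-(methoxymethoxy)phenyl]ethanol | OCCc1ccc(OCOC)c(OCc2ccccc2)c1OC | intermediate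
8 | 2-(benzyloxy)-4-(2-bromoethyl)-3-methoxy-1-(methoxymethoxy)benzene | BrCCc1ccc(OCOC)c(OCc2ccccc2)c1OC | intermediate
9 | 3-ethoxycyclobut-2-en-1-one | CCOC1=CC(=O)C1 | starting material
10 | [2-(ArB)ethyl]magnesium bromide | Br[Mg]CCc1ccc(OCOC)c(OCc2ccccc2)c1OC | intermediate
11 | 3-ethoxy-1-[2-(ArB)ethyl]cyclobut-2-en-1-ol (racemic) | CCOC1=CC(O)(CCc2ccc(OCOC)c(OCc3ccccc3)c2OC)C1 | intermediate
12 | 3-{2-[3-(benzyloxy)-2-methoxy-4-(methoxymethoxy)phenyl]ethyl}cyclobut-2-en-1-one | O=C1CC(CCc2ccc(OCOC)c(OCc3ccccc3)c2OC)=C1 | intermediate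
13 | ethyl 4-methylpent-3-enoate | CCOC(=O)CC=C(C)C | starting material
14 | lithium 1,1-dibromo-5-methylhexa-1,4-dien-2-olate | [Li]OC(CC=C(C)C)=C(Br)Br | intermediate
15 | lithium 5-methylhex-4-en-1-yn-1-olate | [Li]OC#CCC=C(C)C | intermediate
16 | triisopropyl[(5-methylhex-4-en-1-yn-1-yl)oxy]silane | CC(C)=CCC#CO[Si](C(C)C)(C(C)C)C(C)C | intermediate
17 | 5-(ArB)-3-methylidenepent-1-en-1-one (vinylketene) | O=C=CC(=C)CCc1ccc(OCOC)c(OCc2ccccc2)c1OC | intermediate
18 | 4-[4-(ArB)but-1-en-2-yl]-2-prenyl-3-(triisopropylsilyloxy)cyclobut-2-en-1-one (racemic) | O=C1C(CC=C(C)C)=C(O[Si](C(C)C)(C(C)C)C(C)C)C1C(=C)CCc1ccc(OCOC)c(OCc2ccccc2)c1OC | intermediate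
19 | 7-(ArB)-5-methylidene-2-prenyl-3-(triisopropylsilyloxy)hepta-1,3-dien-1-one, ketene carbon and vinyl group cis on the C3=C4 bond | O=C=C(CC=C(C)C)/C(O[Si](C(C)C)(C(C)C)C(C)C)=C\C(=C)CCc1ccc(OCOC)c(OCc2ccccc2)c1OC | intermediate
20 | 5-[2-(ArB)ethyl]-2-prenyl-3-(triisopropylsilyloxy)cyclohexa-2,4-dien-1-one | O=C1CC(CCc2ccc(OCOC)c(OCc3ccccc3)c2OC)=CC(O[Si](C(C)C)(C(C)C)C(C)C)=C1CC=C(C)C | intermediate
21 | 5-{2-[3-(benzyloxy)-2-methoxy-4-(methoxymethoxy)phenyl]ethyl}-2-(3-methylbut-2-enyl)-3-(triisopropylsilyloxy)phenol | Oc1cc(CCc2ccc(OCOC)c(OCc3ccccc3)c2OC)cc(O[Si](C(C)C)(C(C)C)C(C)C)c1CC=C(C)C | intermediate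
22 | 5-[2-(ArB)ethyl]-2-(3-methylbut-2-enyl)benzene-1,3-diol | Oc1cc(CCc2ccc(OCOC)c(OCc3ccccc3)c2OC)cc(O)c1CC=C(C)C | intermediate
23 | 2-(benzyloxy)-4-{2-[3,5-dimethoxy-4-(3-methylbut-2-enyl)phenyl]ethyl}-3-methoxy-1-(methoxymethoxy)benzene | COc1cc(CCc2ccc(OCOC)c(OCc3ccccc3)c2OC)cc(OC)c1CC=C(C)C | intermediate
24 | 2-(benzyloxy)-4-{2-[3,5-dimethoxy-4-(3-methylbut-2-enyl)phenyl]ethyl}-3-methoxyphenol | COc1cc(CCc2ccc(O)c(OCc3ccccc3)c2OC)cc(OC)c1CC=C(C)C | intermediate
25 | 2-(benzyloxy)-4-{2-[3,5-dimethoxy-4-(3-methylbut-2-enyl)phenyl]ethyl}-3-methoxyphenyl acetate | COc1cc(CCc2ccc(OC(C)=O)c(OCc3ccccc3)c2OC)cc(OC)c1CC=C(C)C | intermediate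
26 | 4-{2-[3,5-dimethoxy-4-(3-methylbut-2-enyl)phenyl]ethyl}-2-hydroxy-3-methoxyphenyl acetate | COc1cc(CCc2ccc(OC(C)=O)c(O)c2OC)cc(OC)c1CC=C(C)C | target

Total step count: 13. Longest linear sequence: 12 steps (steps 1–7 and 9–13, from 1 to 26); step 8 is the only step of the second branch.

Steps most likely to fail

Step 9. The vinylketene may be diverted into dimers or into acylation of the product phenol, or the cascade may stall at the alkenylcyclobutenone stage. The fallback takes ring A from an intact arene; it sets out from aldehyde 4 and comes back to the route at 23. Commercial (4-bromo-3,5-dimethoxyphenyl)methanol F1 is converted with n-BuLi (2.2 equiv, THF, −78 °C) into lithium (4-lithio-3,5-dimethoxyphenyl)methanolate F2, which is allylated with 1-bromo-3-methylbut-2-ene in the presence of CuBr·SMe2 (cat.) to give [3,5-dimethoxy-4-(3-methylbut-2-enyl)phenyl]methanol F3. Appel bromination (CBr4, PPh3) should give 5-(bromomethyl)-1,3-dimethoxy-2-(3-methylbut-2-enyl)benzene F4, and Arbuzov reaction with P(OEt)3 diethyl [3,5-dimethoxy-4-(3-methylbut-2-enyl)benzyl]phosphonate F5. Horner–Wadsworth–Emmons olefination of F5 with 4 (NaH, THF) should give (E)-2-(benzyloxy)-4-{2-[3,5-dimethoxy-4-(3-methylbut-2-enyl)phenyl]ethenyl}-3-methoxy-1-(methoxymethoxy)benzene F6. Diimide (TsNHNH2, NaOAc, THF–H2O, reflux) should saturate the disubstituted stilbene alkene much faster than the trisubstituted prenyl alkene and give 23.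

Step 8. The carbenoid base may deprotonate the unusually acidic α-position of the β,γ-unsaturated ester instead of adding to the carbonyl, which leads to double-bond migration and self-condensation. The fallback reaches the ynolate by oxidation of an acetylide. It does not set out from a numbered compound but from commercial 1-bromo-3-methylbut-2-ene F7, which replaces ester 13, and it comes back at ynolate 15. CuCl-catalysed coupling of F7 with ethynylmagnesium bromide (THF) should give 5-methylhex-4-en-1-yne F8. LiN(SiMe3)2 (THF, −78 °C) converts it into lithium 5-methylhex-4-en-1-yn-1-ide F9, whose oxidation with LiOOt-Bu (from t-BuOOH and LiN(SiMe3)2, −78 → 0 °C) gives 15. Silylation as in step 8 then gives 16.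

Step 13. The Lewis acid may add HCl to the prenyl alkene or trigger its cationic cyclisation, or the acetyl group may move from O4 to the freed O3. The fallback removes the benzyl group reductively before any acetate is present; it sets out from phenol 24 and comes back at target 26. Lithium 4,4′-di-tert-butylbiphenylide (THF, −78 °C) should cleave the benzyl ether to 4-{2-[3,5-dimethoxy-4-(3-methylbut-2-enyl)phenyl]ethyl}-3-methoxybenzene-1,2-diol F10. Mono-acetylation with Ac2O (1.0 equiv) and 2,4,6-collidine in CH2Cl2 at −40 °C then relies on the greater hindrance of O3, which is flanked on both sides, and should give 26.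

Further compounds
F1 | step 9 | (4-bromo-3,5-dimethoxyphenyl)methanol | COc1cc(CO)cc(OC)c1Br
F2 | step 9 | lithium (4-lithio-3,5-dimethoxyphenyl)methanolate | [Li]OCc1cc(OC)c([Li])c(OC)c1
F3 | step 9 | [3,5-dimethoxy-4-(3-methylbut-2-enyl)phenyl]methanol | COc1cc(CO)cc(OC)c1CC=C(C)C
F4 | step 9 | 5-(bromomethyl)-1,3-dimethoxy-2-(3-methylbut-2-enyl)benzene | COc1cc(CBr)cc(OC)c1CC=C(C)C
F5 | step 9 | diethyl [3,5-dimethoxy-4-(3-methylbut-2-enyl)benzyl]phosphonate | CCOP(=O)(Cc1cc(OC)c(CC=C(C)C)c(OC)c1)OCC
F6 | step 9 | (E)-2-(benzyloxy)-4-{2-[3,5-dimethoxy-4-(3-methylbut-2-enyl)phenyl]ethenyl}-3-methoxy-1-(methoxymethoxy)benzene | COc1cc(/C=C/c2ccc(OCOC)c(OCc3ccccc3)c2OC)cc(OC)c1CC=C(C)C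
F7 | step 8 | 1-bromo-3-methylbut-2-ene | CC(C)=CCBr
F8 | step 8 | 5-methylhex-4-en-1-yne | C#CCC=C(C)C
F9 | step 8 | lithium 5-methylhex-4-en-1-yn-1-ide | [Li]C#CCC=C(C)C
F10 | step 13 | 4-{2-[3,5-dimethoxy-4-(3-methylbut-2-enyl)phenyl]ethyl}-3-methoxybenzene-1,2-diol | COc1cc(CCc2ccc(O)c(O)c2OC)cc(OC)c1CC=C(C)C
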